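**Strategy.** Ring A (C4a, C5–C8, C8a; isochromene numbering) holds a tertiary C7 alcohol next to the C8 ketone and an enone β-carbon C4a in a 1,4 relationship. This is the pattern of an opened 7-oxanorbornene whose C7 oxygen was a furan oxygen. A catalytic asymmetric Diels–Alder reaction of a tetrasubstituted 3-silyloxyfuran (C7, C8, C8a, C4a) with an (E)-β-aroyloxyacryloyl imide (C5, C6) forms C5–C4a and C6–C7 at once and sets both stereocentres. The imide carbonyl on C5 only steers regiochemistry; after fluoride-triggered bridge opening it is removed by radical decarboxylation. Sonogashira coupling and gold-catalysed 6-endo cycloisomerisation then build the pyran ring.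

Key step: step 12

Remark: atoms are numbered as in the isochromene core of the target (C1, O2, C3, C4, C4a, C5, C6, C7, C8, C8a), also in the furan and in the bridged intermediates.
Remark: compound 4 is used as the racemate; the stereocentre it brings disappears in step 3.

**Furan fragment**

Step 1
Reactants: 1 ethyl 3-(trimethylsilyl)prop-2-ynoate; 2 ethyl acetate
Product: 3 ethyl 3-oxo-5-(trimethylsilyl)pent-4-ynoate
Conditions: LiN(i-Pr)2 (LDA, 2.2 equiv), 2, THF, −78 °C; then 1, −78 to −40 °C; AcOH quench
Reagents that add atoms: none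
Why: Crossed Claisen condensation, in which the lithium enolate of ethyl acetate adds to the ester carbonyl of 1 (the silyl group shields the β-carbon against conjugate addition) and the second equivalent of base drives the reaction by deprotonating the β-keto ester.

Step 2
Reactants: 3 ethyl 3-oxo-5-(trimethylsilyl)pent-4-ynoate; 4 2-bromopropanoyl bromide (racemic)
Product: 6 ethyl 5-methyl-4-oxo-2-[(trimethylsilyl)ethynyl]-4,5-dihydrofuran-3-carboxylate (racemic), via C-acylated bromo tricarbonyl ester 5 (not isolated)
Conditions: MgCl2, pyridine, CH2Cl2, 0 °C, then 4; then Et3N, rt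
Reagents that add atoms: none
Why: C-acylation of the magnesium enolate of the β-keto ester followed by intramolecular O-alkylation of the tricarbonyl enolate by the α-bromoketone (5-exo-tet) should give the 3(2H)-furanone, the usual route to 4-oxo-4,5-dihydrofuran-3-carboxylates from β-keto esters and α-haloacyl halides.

Step 3
Reactants: 6 ethyl 5-methyl-4-oxo-2-[(trimethylsilyl)ethynyl]-4,5-dihydrofuran-3-carboxylate
Product: 7 ethyl 5-methyl-4-[(triisopropylsilyl)oxy]-2-[(trimethylsilyl)ethynyl]furan-3-carboxylate
Conditions: i-Pr3SiOTf, Et3N, CH2Cl2, 0 °C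
Reagents that add atoms: triisopropylsilyl trifluoromethanesulfonate, CC(C)[Si](OS(=O)(=O)C(F)(F)F)(C(C)C)C(C)C
Why: O-silylation of the furanone enolate (silyl enol ether formation), driven by aromatisation to the 3-silyloxyfuran, which also removes the stereocentre.

Step 4
Reactants: 7 ethyl 5-methyl-4-[(triisopropylsilyl)oxy]-2-[(trimethylsilyl)ethynyl]furan-3-carboxylate
Product: 8 {5-methyl-4-[(triisopropylsilyl)oxy]-2-[(trimethylsilyl)ethynyl]furan-3-yl}methanol
Conditions: i-Bu2AlH (DIBAL-H, 2.5 equiv), CH2Cl2, −78 to −20 °C; aqueous potassium sodium tartrate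
Reagents that add atoms: none
Why: Hydride reduction of the furoate ester to the primary alcohol at low temperature, where the silyl enol ether and the silylalkyne are inert.

Step 5
Reactants: 8 {5-methyl-4-[(triisopropylsilyl)oxy]-2-[(trimethylsilyl)ethynyl]furan-3-yl}methanol
Product: 9 3-{[(tert-butyldimethylsilyl)oxy]methyl}-5-methyl-4-[(triisopropylsilyl)oxy]-2-[(trimethylsilyl)ethynyl]furan
Conditions: t-BuMe2SiCl, imidazole, DMF, rt
Reagents that add atoms: tert-butyldimethylsilyl chloride, CC(C)(C)[Si](C)(C)Cl
Why: Standard silylation of the primary alcohol, so that it can neither be acylated by nor add to the enol-ester dienophile in step 12.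

**Aryl acid and dienophile**

Step 6
Reactants: 10 2,3,4-trimethoxy-6-methylbenzaldehyde
Product: 11 2,3,4-trihydroxy-6-methylbenzaldehyde
Conditions: BBr3 (4 equiv), CH2Cl2, −78 °C to rt; H2O
Reagents that add atoms: none
Why: Exhaustive Lewis-acid cleavage of the three aryl methyl ethers by BBr3.

Step 7
Reactants: 11 2,3,4-trihydroxy-6-methylbenzaldehyde
Product: 12 2-hydroxy-3,4-bis(methoxymethoxy)-6-methylbenzaldehyde
Conditions: MeOCH2Cl (2.1 equiv), i-Pr2NEt, CH2Cl2, 0 °C
Reagents that add atoms: chloromethyl methyl ether, COCCl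
Why: Selective O-alkylation of the two non-chelated phenols, since the C2 hydroxyl is held in a hydrogen bond to the aldehyde and should stay free under amine-base conditions.

Step 8
Reactants: 12 2-hydroxy-3,4-bis(methoxymethoxy)-6-methylbenzaldehyde
Product: 13 2-methoxy-3,4-bis(methoxymethoxy)-6-methylbenzaldehyde
Conditions: MeI, K2CO3, DMF, 40 °C
Reagents that add atoms: iodomethane, CI
Why: Williamson methylation of the remaining chelated phenol under carbonate conditions.

Step 9
Reactants: 13 2-methoxy-3,4-bis(methoxymethoxy)-6-methylbenzaldehyde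
Product: 14 2-methoxy-3,4-bis(methoxymethoxy)-6-methylbenzoic acid
Conditions: NaClO2, NaH2PO4, 2-methyl-2-butene, t-BuOH/H2O, rt
Reagents that add atoms: sodium chlorite, [Na+].[O-]Cl=O
Why: Pinnick oxidation of the hindered aldehyde to the acid, with the alkene scavenging HOCl so that the electron-rich ring and the acetals are spared.

Step 10
Reactants: 15 propiolic acid; 16 oxazolidin-2-one
Product: 17 3-propioloyloxazolidin-2-one
Conditions: DCC, DMAP (5 mol%), CH2Cl2, 0 °C to rt
Reagents that add atoms: none
Why: Carbodiimide-mediated N-acylation of the oxazolidinone (Steglich-type activation with DMAP catalysis) should give the ynoyl imide.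

Step 11
Reactants: 14 2-methoxy-3,4-bis(methoxymethoxy)-6-methylbenzoic acid; 17 3-propioloyloxazolidin-2-one
Product: 18 (E)-3-oxo-3-(2-oxooxazolidin-3-yl)prop-1-en-1-yl 2-methoxy-3,4-bis(methoxymethoxy)-6-methylbenzoate
Conditions: DABCO (10 mol%), MeCN, 0 °C to rt
Reagents that add atoms: none
Why: Amine-catalysed conjugate addition of a carboxylic acid to an activated alkyne (DABCO adds first and the carboxylate then displaces the ammonium group), which should give the thermodynamically preferred E enol ester.

**Union and endgame**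

Step 12
Reactants: 9 3-{[(tert-butyldimethylsilyl)oxy]methyl}-5-methyl-4-[(triisopropylsilyl)oxy]-2-[(trimethylsilyl)ethynyl]furan; 18 (E)-3-oxo-3-(2-oxooxazolidin-3-yl)prop-1-en-1-yl 2-methoxy-3,4-bis(methoxymethoxy)-6-methylbenzoate
Product: 19 Diels–Alder adduct, a 7-oxabicyclo[2.2.1]hept-2-ene numbered C1 = methyl-bearing bridgehead (C7 of the target), C2 = OSi(i-Pr)3, C3 = CH2OSiMe2t-Bu, C4 = (trimethylsilyl)ethynyl bridgehead (C4a), C5 = endo 2-oxooxazolidine-3-carbonyl, C6 = exo aroyloxy; (1R,4S,5R,6R)
Conditions: Cu(SbF6)2 (10 mol%, from CuCl2 and AgSbF6), (R,R)-tBu-box = 2,2'-(propane-2,2-diyl)bis[(4R)-4-tert-butyl-4,5-dihydrooxazole] (11 mol%), 4 Å molecular sieves, CH2Cl2, −78 °C; pyridine quench at −78 °C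
Reagents that add atoms: none
Why: Normal-demand Diels–Alder reaction in which the copper bis(oxazoline) complex chelates the two imide carbonyls of 18 (s-cis enoyl group, square-planar chelate) and lowers its LUMO, so that the electron-rich furan 9 should add at −78 °C with the bond from the most nucleophilic terminus C7 (α to the silyloxy-bearing C8) to the β-carbon C6 leading and the C4a–C5 bond closing the ring; this orbital bias secures the regiochemistry and is the only reason for the acyl group on C5. The closest known reaction types are the copper bis(oxazoline)-catalysed cycloaddition of furan with acryloyl oxazolidinones and the Diels–Alder reactions of 3-silyloxy- and 3-alkoxyfurans. Ring A is closed in the [4+2] mode, suprafacial on both partners, giving the oxygen-bridged bicycle in which the former furan oxygen spans C7 and C4a. The E geometry of 18 is transferred to a trans C5/C6 relationship, and the endo transition state (chelated imide under C8=C8a, away from the oxygen bridge) places the aroyloxy group exo, that is syn to the bridge oxygen on C7, which is the cis C6–O/C7–O relationship of the target, so C6 and C7 are set together. The (R,R) ligand shields the re face of C5, so the furan should add to the si face, which corresponds to 6R,7R after bridge opening. The step needs kinetic endo control and survival of the acid-labile silyl enol ether adduct, which the low temperature, the mild chelating Lewis acid and the cold basic quench are meant to secure.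

Step 13
Reactants: 19 Diels–Alder adduct
Product: 21 bridged carboxylic acid (as 19 with CO2H on C5; 1R,4S,5R,6R), via bridged peroxy acid 20 (not isolated)
Conditions: LiOH, H2O2, THF/H2O (3:1), 0 °C; then aqueous Na2SO3; cold dilute HCl to pH 4
Reagents that add atoms: hydrogen peroxide, OO
Why: Hydroperoxide cleavage of the N-acyl oxazolidinone at the exocyclic carbonyl followed by sulfite reduction of the peracid, in which the silyl enol ether blocks enolisation towards C8a so the bridge stays closed and the doubly ortho-substituted aryl ester resists attack.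

Step 14
Reactants: 21 bridged carboxylic acid
Product: 23 (5S,6R,7R)-6-aroyloxy-4a-ethynyl-7-hydroxy-8a-(hydroxymethyl)-7-methyl-8-oxocyclohex-8a(4a)-ene-5-carboxylic acid (target numbering; cyclohexenone with C8a=C4a), via ring-opened enone silyl ether 22 (not isolated)
Conditions: Bu4NF (TBAF, 4 equiv), THF, −40 °C; then AcOH (6 equiv), 0 °C to rt
Reagents that add atoms: none
Why: Fluoride cleaves the enol silyl group and the resulting enolate expels the bridge oxygen from C4a (E1cB β-elimination, the known opening of 7-oxanorbornan-2-one enolates) to give the C8a=C4a enone and the C7 alkoxide without touching C6 or C7, while the C5 carboxylate prevents deprotonation at C5 and hence loss of the aroate, the C-silyl group falls off in the same stage, and the buffered second stage removes the primary silyl ether without a free alkoxide next to the ynone.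

Step 15
Reactants: 23 enone diol carboxylic acid
Product: 25 (6R,7R)-4a-ethynyl-7-hydroxy-8a-(hydroxymethyl)-7-methyl-8-oxocyclohex-8a(4a)-en-6-yl 2-methoxy-3,4-bis(methoxymethoxy)-6-methylbenzoate (target numbering; C5 is CH2), via thiohydroxamate ester 24 (not isolated)
Conditions: 1-hydroxypyridine-2(1H)-thione, DCC, DMAP (cat.), CH2Cl2, dark, rt; then t-BuSH, visible light, 15 °C
Reagents that add atoms: none
Why: Barton decarboxylation, in which the thiohydroxamate ester fragments under light to the C5 radical (now allylic to C4a=C8a and no longer homoallylic to a strained alkene) that should take hydrogen from the thiol at the less substituted terminus and keep the conjugated enone, with C6 and C7 not involved.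

Step 16
Reactants: 25 enone diol with terminal alkyne; 26 (E)-3-iodoacrylic acid
Product: 27 (E)-5-[(6R,7R)-6-aroyloxy-7-hydroxy-8a-(hydroxymethyl)-7-methyl-8-oxocyclohex-8a(4a)-en-4a-yl]pent-2-en-4-ynoic acid (target numbering)
Conditions: PdCl2(PPh3)2 (5 mol%), CuI (10 mol%), Et3N, THF, rt; work-up at pH 4
Reagents that add atoms: none
Why: Sonogashira coupling of the terminal alkyne with the vinyl iodide with retention of the E geometry, the free acid being carried as its ammonium salt and triethylamine being too weak a base to deprotonate C5.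

Step 17
Reactants: 27 enynoic acid
Product: 28 bis(methoxymethyl) ether of the target, (E)-3-[(6R,7R)-6-aroyloxy-7-hydroxy-7-methyl-8-oxo-5,6,7,8-tetrahydro-1H-isochromen-3-yl]acrylic acid with aroyl = 2-methoxy-3,4-bis(methoxymethoxy)-6-methylbenzoyl
Conditions: Ph3PAuNTf2 (5 mol%), CH2Cl2, rt
Reagents that add atoms: none
Why: Gold-catalysed 6-endo-dig hydroalkoxylation (the cycloisomerisation of 2-alkynylbenzyl-alcohol-type substrates to 1H-isochromenes), in which the C1 hydroxyl should attack C3, the alkyne carbon remote from the electron-poor enone, and protodeauration gives the 2H-pyran, while the E-configured acid cannot reach the alkyne.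

Step 18
Reactants: 28 bis(methoxymethyl) ether of the target
Product: 29 CNP0446308.2, (E)-3-[(6R,7R)-6-(3,4-dihydroxy-2-methoxy-6-methylbenzoyloxy)-7-hydroxy-7-methyl-8-oxo-5,6,7,8-tetrahydro-1H-isochromen-3-yl]acrylic acid
Conditions: TFA/CH2Cl2 (1:5), 0 °C to rt; aqueous work-up
Reagents that add atoms: none
Why: Acidolysis of the two aryl methoxymethyl acetals, which the vinylogous ester, the tertiary ketol and the hindered benzoate should tolerate, and which uses no base that could trigger loss of the aroate.

**Compound list**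

1 | ethyl 3-(trimethylsilyl)prop-2-ynoate | CCOC(=O)C#C[Si](C)(C)C | starting material
2 | ethyl acetate | CCOC(C)=O | starting material
3 | ethyl 3-oxo-5-(trimethylsilyl)pent-4-ynoate | CCOC(=O)CC(=O)C#C[Si](C)(C)C | intermediate
4 | 2-bromopropanoyl bromide (racemic) | CC(Br)C(Br)=O | starting material
5 | ethyl 4-bromo-3-oxo-2-[3-(trimethylsilyl)prop-2-ynoyl]pentanoate (racemic, not isolated) | CCOC(=O)C(C(=O)C#C[Si](C)(C)C)C(=O)C(C)Br | intermediate
6 | ethyl 5-methyl-4-oxo-2-[(trimethylsilyl)ethynyl]-4,5-dihydrofuran-3-carboxylate (racemic) | CCOC(=O)C1=C(C#C[Si](C)(C)C)OC(C)C1=O | intermediate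
7 | ethyl 5-methyl-4-[(triisopropylsilyl)oxy]-2-[(trimethylsilyl)ethynyl]furan-3-carboxylate | CCOC(=O)c1c(C#C[Si](C)(C)C)oc(C)c1O[Si](C(C)C)(C(C)C)C(C)C | intermediate
8 | {5-methyl-4-[(triisopropylsilyl)oxy]-2-[(trimethylsilyl)ethynyl]furan-3-yl}methanol | OCc1c(C#C[Si](C)(C)C)oc(C)c1O[Si](C(C)C)(C(C)C)C(C)C | intermediate
9 | 3-{[(tert-butyldimethylsilyl)oxy]methyl}-5-methyl-4-[(triisopropylsilyl)oxy]-2-[(trimethylsilyl)ethynyl]furan | CC(C)(C)[Si](C)(C)OCc1c(C#C[Si](C)(C)C)oc(C)c1O[Si](C(C)C)(C(C)C)C(C)C | intermediate
10 | 2,3,4-trimethoxy-6-methylbenzaldehyde | COc1cc(C)c(C=O)c(OC)c1OC | starting material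
11 | 2,3,4-trihydroxy-6-methylbenzaldehyde | Cc1cc(O)c(O)c(O)c1C=O | intermediate
12 | 2-hydroxy-3,4-bis(methoxymethoxy)-6-methylbenzaldehyde | COCOc1cc(C)c(C=O)c(O)c1OCOC | intermediate
13 | 2-methoxy-3,4-bis(methoxymethoxy)-6-methylbenzaldehyde | COCOc1cc(C)c(C=O)c(OC)c1OCOC | intermediate
14 | 2-methoxy-3,4-bis(methoxymethoxy)-6-methylbenzoic acid | COCOc1cc(C)c(C(=O)O)c(OC)c1OCOC | intermediate
15 | propiolic acid | C#CC(=O)O | starting material
16 | oxazolidin-2-one | O=C1NCCO1 | starting material
17 | 3-propioloyloxazolidin-2-one | C#CC(=O)N1CCOC1=O | intermediate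
18 | (E)-3-oxo-3-(2-oxooxazolidin-3-yl)prop-1-en-1-yl 2-methoxy-3,4-bis(methoxymethoxy)-6-methylbenzoate | COCOc1cc(C)c(C(=O)O/C=C/C(=O)N2CCOC2=O)c(OC)c1OCOC | intermediate
19 | (1R,4S,5R,6R) Diels–Alder adduct: 7-oxabicyclo[2.2.1]hept-2-ene with 1-methyl, 2-OSi(i-Pr)3, 3-CH2OSiMe2t-Bu, 4-(trimethylsilyl)ethynyl, 5-endo-(2-oxooxazolidine-3-carbonyl), 6-exo-aroyloxy | C[C@]12O[C@](C#C[Si](C)(C)C)(C(CO[Si](C)(C)C(C)(C)C)=C1O[Si](C(C)C)(C(C)C)C(C)C)[C@H](C(=O)N1CCOC1=O)[C@H]2OC(=O)c1c(C)cc(OCOC)c(OCOC)c1OC | intermediate
20 | bridged peroxy acid (as 19 with C5 CO3H; not isolated) | C[C@]12O[C@](C#C[Si](C)(C)C)(C(CO[Si](C)(C)C(C)(C)C)=C1O[Si](C(C)C)(C(C)C)C(C)C)[C@H](C(=O)OO)[C@H]2OC(=O)c1c(C)cc(OCOC)c(OCOC)c1OC | intermediate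
21 | bridged carboxylic acid (as 19 with C5 CO2H; 1R,4S,5R,6R) | C[C@]12O[C@](C#C[Si](C)(C)C)(C(CO[Si](C)(C)C(C)(C)C)=C1O[Si](C(C)C)(C(C)C)C(C)C)[C@H](C(=O)O)[C@H]2OC(=O)c1c(C)cc(OCOC)c(OCOC)c1OC | intermediate
22 | ring-opened enone acid with C1 O-silyl ether and terminal alkyne (5S,6R,7R, target numbering; not isolated) | COCOc1cc(C)c(C(=O)O[C@@H]2[C@@H](C(=O)O)C(C#C)=C(CO[Si](C)(C)C(C)(C)C)C(=O)[C@]2(C)O)c(OC)c1OCOC | intermediate
23 | enone diol carboxylic acid (5S,6R,7R, target numbering) | COCOc1cc(C)c(C(=O)O[C@@H]2[C@@H](C(=O)O)C(C#C)=C(CO)C(=O)[C@]2(C)O)c(OC)c1OCOC | intermediate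
24 | 2-thioxopyridin-1(2H)-yl ester of 23 (thiohydroxamate ester; not isolated) | COCOc1cc(C)c(C(=O)O[C@@H]2[C@@H](C(=O)ON3C=CC=CC3=S)C(C#C)=C(CO)C(=O)[C@]2(C)O)c(OC)c1OCOC | intermediate
25 | decarboxylated enone diol with terminal alkyne (6R,7R, target numbering) | COCOc1cc(C)c(C(=O)O[C@@H]2CC(C#C)=C(CO)C(=O)[C@]2(C)O)c(OC)c1OCOC | intermediate
26 | (E)-3-iodoacrylic acid | OC(=O)/C=C/I | starting material
27 | (E)-enynoic acid (6R,7R, target numbering) | COCOc1cc(C)c(C(=O)O[C@@H]2CC(C#C/C=C/C(=O)O)=C(CO)C(=O)[C@]2(C)O)c(OC)c1OCOC | intermediate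
28 | bis(methoxymethyl) ether of the target (6R,7R) | COCOc1cc(C)c(C(=O)O[C@@H]2CC3=C(COC(/C=C/C(=O)O)=C3)C(=O)[C@]2(C)O)c(OC)c1OCOC | intermediate
29 | CNP0446308.2 (6R,7R) | COc1c(O)c(O)cc(C)c1C(=O)O[C@@H]1CC2=C(COC(/C=C/C(=O)O)=C2)C(=O)[C@]1(C)O | target

**Step count and risks**

Total step count: 18. Longest linear sequence: 12 steps (steps 1–5 and 12–18).

Steps most likely to fail:

1. Step 12 (key Diels–Alder). What may go wrong: erosion of endo and facial selectivity through cycloreversion, or Lewis-acid-induced ionisation of the vinylogous acetal in the adduct (bridge opening with silyl transfer) before the imide has been removed. Fallback, which replaces catalyst control by a covalently bound auxiliary and separation of diastereomers: from acid 14, DABCO-catalysed addition to (S)-4-benzyl-3-propioloyloxazolidin-2-one F1 (from 15 and (S)-4-benzyloxazolidin-2-one with DCC/DMAP) should give the auxiliary-bearing dienophile F2. A chelate-controlled Diels–Alder reaction of F2 with furan 9 (Et2AlCl, CH2Cl2, −78 °C), in which the benzyl group blocks the re face of C5, should give the endo adduct F3, purified by chromatography. LiOH/H2O2 then releases acid 21, where the route is rejoined.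

2. Step 14 (bridge opening and desilylation). What may go wrong: under basic fluoride the freshly formed enone loses the aroate by vinylogous β-elimination, the aroyl group migrates to the C7 alkoxide, or the liberated C1 alkoxide adds to the ynone. Fallback, which replaces the fluoride-generated enolate by a Lewis-acid ionisation: from 21, Me3SiOTf and 2,6-lutidine (CH2Cl2, −78 °C) silylate the bridge oxygen and trigger vinylogous ionisation of the C4a–O bond with loss of the enol silyl group. After aqueous work-up this gives the enone C7 trimethylsilyl ether F4, which still holds the primary silyl ether and the C-silyl group. Buffered fluoride (Bu4NF/AcOH, THF, rt) then removes the three silyl groups without an enolate stage and gives 23.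

3. Step 17 (cycloisomerisation). What may go wrong: competing 5-exo-dig closure by attack at C4, giving an alkylidene dihydrofuran, or sequestration of the catalyst by the acid and ketol. Fallback, which replaces π-acid catalysis by electrophile-induced cyclisation and reduction: from 27, iodocyclisation (I2, NaHCO3, MeCN), which favours the 6-endo mode for this substrate type, should give the 4-iodo-1H-isochromene F5. Hydrodeiodination with Pd(OAc)2, PPh3, HCO2H and Et3N (DMF, rt) then gives 28.

Further compounds
F1 | step 12 | (S)-4-benzyl-3-propioloyloxazolidin-2-one | C#CC(=O)N1[C@@H](Cc2ccccc2)COC1=O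
F2 | step 12 | (E)-3-[(S)-4-benzyl-2-oxooxazolidin-3-yl]-3-oxoprop-1-en-1-yl 2-methoxy-3,4-bis(methoxymethoxy)-6-methylbenzoate | COCOc1cc(C)c(C(=O)O/C=C/C(=O)N2[C@@H](Cc3ccccc3)COC2=O)c(OC)c1OCOC
F3 | step 12 | endo adduct as 19 carrying the (S)-4-benzyl-2-oxooxazolidine-3-carbonyl group on C5 | C[C@]12O[C@](C#C[Si](C)(C)C)(C(CO[Si](C)(C)C(C)(C)C)=C1O[Si](C(C)C)(C(C)C)C(C)C)[C@H](C(=O)N1[C@@H](Cc3ccccc3)COC1=O)[C@H]2OC(=O)c1c(C)cc(OCOC)c(OCOC)c1OC
F4 | step 14 | ring-opened enone acid with C7 trimethylsilyl ether, C1 tert-butyldimethylsilyl ether and (trimethylsilyl)ethynyl group (5S,6R,7R, target numbering) | COCOc1cc(C)c(C(=O)O[C@@H]2[C@@H](C(=O)O)C(C#C[Si](C)(C)C)=C(CO[Si](C)(C)C(C)(C)C)C(=O)[C@]2(C)O[Si](C)(C)C)c(OC)c1OCOC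
F5 | step 17 | 4-iodo derivative of 28 | COCOc1cc(C)c(C(=O)O[C@@H]2CC3=C(COC(/C=C/C(=O)O)=C3I)C(=O)[C@]2(C)O)c(OC)c1OCOC
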